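## Structural features

The target is a cis-fused bicycle: a 1,2-dioxane (O1, O2, C3, C4, C5, C6) fused across C3–C4 to a γ-lactone (C1 carbonyl, C2, C3, C4 and the ring oxygen on C4). The chain is numbered C1 to C14, with C14 the benzylic CH2. C4 and C6 are fully substituted, each carries a methyl group, and they are separated by the unfunctionalised C5 methylene. C6 carries the chain C7H2–C8H(CH3)–C9H2–C10(CH3)=C11H–C12(CH3)=C13H–C14H2Ph. The configuration is 3S,4S,6R,8R,10E,12E: the two ring methyls are cis, while C2, the lactone oxygen and C7 lie on the other face, so in the chair with both methyls equatorial the C4–O and C6–C7 bonds are axial. C3 and C4 are adjacent and tied by the ring fusion, C6 is 1,3 to C4, and C8 is insulated from the ring by C7. The fragile groups are the O–O bond (hydrogenation, low-valent metals, phosphines, hard carbanions), the acidic C2–H (retro-oxa-Michael opening of the dioxane) and the 1,3-diene (acid, singlet oxygen, radicals, metal hydrides). The real difficulty is C6, a quaternary peroxide carbon whose two carbon substituents (CH3 and C7H2R) are sterically alike, so a dioxane closure by O–C bond formation has no handle to set it. The second difficulty is C8, which cannot be built by reductive methods once the peroxide is present. The key step exploits that C6, once the C6–C7 bond is removed, is a ketal-level carbon bonded to O1 inside the dioxane: as a ring-bound peroxycarbenium ion (C6=O1+) it distinguishes axial from equatorial entry, which size alone cannot do.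

## Logic of the disconnections

**25 to 21 and 22.** The C11–C12 bond between the two alkenes is cut. The diene is a π-nucleophile and is acid-sensitive, so it is kept out of the Lewis-acidic key step and added last by a palladium-catalysed coupling of two sp2 carbons. The gain is a core that carries only a vinyl iodide. The forward step must leave the O–O bond and the lactone untouched and needs a regiodefined alkenyl metal from 22.

**21 to 9 and 18 (through 19 and 20).** The C6–C7 bond is cut. This is the only cut that turns the sterically undifferentiated quaternary centre into a ring-bound cation (20), whose faces differ stereoelectronically. The gain is large: the whole C7–C11 unit with C8 preset arrives in one piece from 18, and the core 9 carries only C3 and C4, one derived from the other. The forward step needs an sp3 carbon nucleophile (19) that adds to 20 faster than it transfers hydride or attacks the O–O bond, and it needs ionisation of the exocyclic C6–OMe bond, not the ring C6–O1 bond.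

**9 to 7 (through 8).** The O2–C3 bond and both C6–O bonds are cut. Ozonolysis in methanol supplies both peroxide oxygens and raises C6 to the ketal level in one operation, and the oxa-Michael closure relays C3 from C4 through the cis ring fusion. The forward step needs ozone to select the 1,1-disubstituted alkene over the butenolide and the Criegee fragmentation to place the peroxide on C6.

**7 to 4 and 5 (through 6).** The C2=C3 bond and the C1–O bond are cut. One reagent (5) delivers C1 and C2 and closes the butenolide with the Z geometry enforced by the ring. The demand is addition of a hindered tertiary hydroxyl to the cumulene before the aldehyde degrades.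

**4 to 3, and 3 to 1 and 2.** The C5–C6 bond is cut and C3 is adjusted in oxidation level. C4 is bought as the only stereocentre of 1 and is never touched. The demand is epoxide opening at the CH2 terminus and selective oxidation of a primary hydroxyl next to a tertiary one.

**18 to 17 and 16, and 16 to 13 and 14 (through 15).** The C8–C9 bond is cut. An auxiliary-controlled alkylation with an allylic bromide sets C8 and carries the (E)-vinyl iodide in unchanged. The demand is high facial selectivity of the enolate and survival of the vinyl iodide through reduction and iodination.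

**13 to 12 and 10 (through 11).** The C10–CH3 and C11–I bonds are cut. syn-Carbometalation of an alkyne fixes the 10E geometry from a three-carbon commodity. The demand is clean syn addition and iodinolysis with retention.

## Other disconnections considered

**Alternative 1:** (the first that comes to mind) Cut O2–C3. The forward key step is the intramolecular oxa-Michael addition of the tertiary hydroperoxide A1 to its butenolide, with A1 coming from radical hydroperoxidation at C6 (Co(acac)2, O2, Et3SiH; Isayama–Mukaiyama). The closure itself is sound and sets C3 by cis fusion. However, C6 would be fixed when a planar tertiary radical flanked by CH3 and CH2R captures O2, so no facial preference is expected and half the material would be the C6 epimer. The diene would not tolerate the metal hydride conditions either, so the chain would still have to be finished afterwards. The chosen plan sets C6 by a stereoelectronic preference and joins the fragments at the same time.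

**Alternative 2:** Cut O1–C6 and O2–C3 together. The forward key step is a [4+2] cycloaddition of singlet oxygen to the diene C3=C4–C5=C6 of cycloheptadienone A2, held s-cis by an extra C1–C7 bond, to give endoperoxide A3, followed by lactonisation onto C4=C5 and cleavage of C1–C7. This would secure the cis relation of C2 and C7 by geometry. The tether is not optional: without a ring a C6 terminus with an inside methyl cannot reach the s-cis geometry and the ene reaction is expected to take over. The price is a C1–C7 bond whose cleavage must leave an unactivated CH2 next to the C8 stereocentre. A retro-Claisen cleavage needs an acceptor on C7 that the target lacks, and radical or reductive cleavage endangers the O–O bond (a β-peroxy radical closes to an epoxide). The chosen plan reaches the same stereochemical goal without any bond to be removed.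

**Alternative 3:** Cut O2–C3 with inversion. The forward key step is the 6-exo opening of the C3–C4 epoxide of A4 by the C6 hydroperoxide, followed by lactonisation of the released C4 alkoxide. C3 and C4 would both come from one asymmetric epoxidation. C6 would again depend on an unselective hydroperoxidation, and the β,γ-epoxy ester is prone to base-induced elimination to a γ-hydroxy enoate under the conditions that generate the peroxide anion. It needs a catalyst-controlled step for C3/C4 and still leaves C6 open, whereas the chosen plan buys one stereocentre and relays C3 and C6 from it.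

Key step: step 10

Remark: the SMILES is read as the absolute configuration; in the von Baeyer names below, positions 1, 4, 6 and 8 of the 2,3,7-trioxabicyclo[4.3.0]nonan-8-one are C3, C6, C4 and C1 of the numbering above; 1, 2, 5, 10, 14 and 22 are assumed to be catalogue compounds.

## Steps

Step 1
Reactants: 1 (R)-(2-methyloxiran-2-yl)methanol; 2 prop-1-en-2-ylmagnesium bromide
Product: 3 (S)-2,4-dimethylpent-4-ene-1,2-diol
Conditions: 2 (2.5 equiv), CuI (10 mol %), THF, −30 → 0 °C; aq NH4Cl
Reagents that add atoms: none
Why: Copper-catalysed Grignard opening of a 2,2-disubstituted epoxide should occur at the CH2 terminus (SN2), the first equivalent of 2 being spent on the hydroxyl; the C4 stereocentre is not a reacting centre and the degenerate Payne rearrangement of the alkoxide returns the same enantiomer, so the descriptor changes from R to S only through the priority order.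

Step 2
Reactants: 3 (S)-2,4-dimethylpent-4-ene-1,2-diol
Product: 4 (S)-2-hydroxy-2,4-dimethylpent-4-enal
Conditions: SO3·pyridine, DMSO, Et3N, CH2Cl2, 0 °C
Reagents that add atoms: none
Why: Parikh–Doering oxidation should convert the primary hydroxyl and leave the tertiary one; the aldehyde has no α-hydrogen, so C4 cannot epimerise, and the crude product is used directly.

Step 3
Reactants: 4 (S)-2-hydroxy-2,4-dimethylpent-4-enal; 5 (triphenylphosphoranylidene)ketene
Product: 7 (S)-5-methyl-5-(2-methylprop-2-en-1-yl)furan-2(5H)-one, via acyl ylide 6 (not isolated)
Conditions: 5 (1.1 equiv), toluene, 90 °C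
Reagents that add atoms: none
Why: Addition of the hydroxyl to the cumulated ylide should give the ester-stabilised ylide 6, which closes by intramolecular Wittig reaction with the neighbouring aldehyde; the ring enforces the Z alkene and C4 is untouched.

Step 4
Reactants: 7 (S)-5-methyl-5-(2-methylprop-2-en-1-yl)furan-2(5H)-one
Product: 9 (1S,4S,6S)-4-methoxy-4,6-dimethyl-2,3,7-trioxabicyclo[4.3.0]nonan-8-one, via hydroperoxy ketal 8 (not isolated)
Conditions: O3, CH2Cl2–MeOH (4:1), NaHCO3, −78 °C; N2 purge, concentrate cold; then Et2NH (0.5 equiv), CF3CH2OH, 0 °C → rt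
Reagents that add atoms: ozone (O=[O+][O-]); methanol (CO)
Why: Ozone should attack only the electron-rich 1,1-disubstituted alkene, and Criegee fragmentation in methanol should place OOH and OMe on the more substituted carbon (C6) while releasing the CH2 terminus as formaldehyde; the amine then triggers 6-exo-trig oxa-Michael addition of the hydroperoxide to C3, and C3 (S) is relayed from C4 because only the cis-fused bicycle can form. Both C6 anomers are expected (the one drawn, OMe axial and cis to the lactone oxygen, should predominate) and both are carried on.

Step 5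
Reactants: 10 prop-2-yn-1-ol
Product: 12 (E)-3-iodo-2-methylprop-2-en-1-ol, via alkenylalane 11 (not isolated)
Conditions: AlMe3 (3 equiv), Cp2ZrCl2 (0.25 equiv), CH2Cl2, 0 → 23 °C; then I2, THF, −30 → 0 °C
Reagents that add atoms: trimethylaluminium (C[Al](C)C); iodine ([I][I])
Why: Zirconium-catalysed carboalumination (Negishi) adds CH3 and Al syn across the alkyne with Al at the terminus, and iodinolysis with retention should give the E vinyl iodide that becomes C10=C11.

Step 6
Reactants: 12 (E)-3-iodo-2-methylprop-2-en-1-ol
Product: 13 (E)-3-bromo-1-iodo-2-methylprop-1-ene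
Conditions: CBr4, PPh3, CH2Cl2, 0 °C
Reagents that add atoms: carbon tetrabromide (BrC(Br)(Br)Br)
Why: Appel bromination of a primary allylic alcohol under neutral conditions should proceed without allylic transposition or loss of alkene geometry.

Step 7
Reactants: 14 (S)-4-benzyl-3-propanoyl-1,3-oxazolidin-2-one; 13 (E)-3-bromo-1-iodo-2-methylprop-1-ene
Product: 16 (S)-4-benzyl-3-[(2R,4E)-5-iodo-2,4-dimethylpent-4-enoyl]-1,3-oxazolidin-2-one, via sodium enolate 15 (not isolated)
Conditions: NaN(SiMe3)2, THF, −78 °C; then 13, −78 → −45 °C
Reagents that add atoms: none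
Why: Evans alkylation: the chelated Z enolate 15 should be attacked by the allylic bromide on the face opposite the benzyl group, which sets C8 as R; the vinyl iodide is inert to the enolate.

Step 8
Reactants: 16 (S)-4-benzyl-3-[(2R,4E)-5-iodo-2,4-dimethylpent-4-enoyl]-1,3-oxazolidin-2-one
Product: 17 (2R,4E)-5-iodo-2,4-dimethylpent-4-en-1-ol
Conditions: LiBH4, MeOH (1 equiv), Et2O, 0 °C
Reagents that add atoms: none
Why: Reductive cleavage of the N-acyl oxazolidinone with LiBH4 should give the primary alcohol without epimerising C8 or touching the vinyl iodide, and the auxiliary is recovered.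

Step 9
Reactants: 17 (2R,4E)-5-iodo-2,4-dimethylpent-4-en-1-ol
Product: 18 (1E,4R)-1,5-diiodo-2,4-dimethylpent-1-ene
Conditions: I2, PPh3, imidazole, CH2Cl2, 0 °C → rt
Reagents that add atoms: iodine ([I][I])
Why: Appel-type iodination of a β-branched primary alcohol is an SN2 displacement at C7 and does not involve C8.

Step 10
Reactants: 9 (1S,4S,6S)-4-methoxy-4,6-dimethyl-2,3,7-trioxabicyclo[4.3.0]nonan-8-one; 18 (1E,4R)-1,5-diiodo-2,4-dimethylpent-1-ene
Product: 21 (1S,4R,6S)-4-[(2R,4E)-5-iodo-2,4-dimethylpent-4-en-1-yl]-4,6-dimethyl-2,3,7-trioxabicyclo[4.3.0]nonan-8-one, via dialkylzinc 19 (not isolated), via peroxycarbenium triflate 20 (not isolated)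
Conditions: 18 (3 equiv), Et2Zn (neat), CuI (0.3 mol %), 50 °C, then volatiles off in vacuo; then 9, 2,6-di-tert-butyl-4-methylpyridine, CH2Cl2, −78 °C; TMSOTf (1.2 equiv), −78 → −40 °C; aq NaHCO3
Reagents that add atoms: none
Why: Proposed new method: iodine–zinc exchange at the sp3 C–I bond of 18 should give 19, and TMSOTf should silylate the exocyclic methoxy oxygen of 9 (the more basic ketal oxygen) and expel MeOSiMe3 to give the ring-bound peroxycarbenium ion 20, which 19 alkylates at C6; the closest known reaction types are the Lewis acid-mediated substitution of cyclic peroxyketals by allylsilanes and silyl enol ethers and the axial alkylation of cyclic alkoxycarbenium ions by dialkylzinc with TMSOTf, so only the pairing of a peroxycarbenium ion with a dialkylzinc is without precedent. No ring is closed; the step joins the side chain to the core at the quaternary peroxide carbon. The only new stereocentre is C6: the reactive half-chair of 20 should keep C4–CH3 and C3–C2 pseudoequatorial and the C4–O bond pseudoaxial (the arrangement also favoured electrostatically for an oxygen 1,3 to a cationic carbon), and attack along the chair-like axial trajectory places C7 cis to the lactone oxygen and to C2 and leaves the C6 methyl equatorial, which is 6R (4R in the bicyclo name). Both anomers of 9 converge on the same cation, and C8 arrives unchanged from 18. The step needs exocyclic instead of endocyclic C–O ionisation, which the lower basicity of a peroxide oxygen should secure. It also needs alkyl transfer to outrun β-hydride transfer from the β-branched alkylzinc, for which low temperature and a non-coordinating solvent are chosen. Finally the O–O bond and the lactone must be inert to the weakly nucleophilic dialkylzinc, and the vinyl iodide, a poor π-nucleophile, should not compete for the cation.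

Step 11
Reactants: 21 (1S,4R,6S)-4-[(2R,4E)-5-iodo-2,4-dimethylpent-4-en-1-yl]-4,6-dimethyl-2,3,7-trioxabicyclo[4.3.0]nonan-8-one; 22 but-2-yn-1-ylbenzene
Product: 25 (1S,4R,6S)-4,6-dimethyl-4-[(2R,4E,6E)-2,4,6-trimethyl-8-phenylocta-4,6-dien-1-yl]-2,3,7-trioxabicyclo[4.3.0]nonan-8-one (CNP0272658.1), via alkenylzirconocene chloride 23 (not isolated), via alkenylzinc chloride 24 (not isolated)
Conditions: 22 (2.0 equiv), Cp2Zr(H)Cl (2.2 equiv), THF, 40 °C; then 22 (0.4 equiv); ZnCl2 (THF), 0 °C; then 21, Pd2(dba)3 (2.5 mol %), tri(2-furyl)phosphine (10 mol %), THF, rt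
Reagents that add atoms: none
Why: syn-Hydrozirconation should place Zr on the methyl-bearing alkyne carbon (the smaller substituent, improved by equilibration with a slight excess of Cp2Zr(H)Cl) to give 23, which sets 12E; transmetalation to 24 and Negishi coupling with the vinyl iodide proceed with retention at both alkenes, and a weakly nucleophilic phosphine at room temperature is chosen to spare the O–O bond.

## Compound list

1 | (R)-(2-methyloxiran-2-yl)methanol | OC[C@]1(C)CO1 | starting material
2 | prop-1-en-2-ylmagnesium bromide | CC(=C)[Mg]Br | starting material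
3 | (S)-2,4-dimethylpent-4-ene-1,2-diol | C=C(C)C[C@](C)(O)CO | intermediate
4 | (S)-2-hydroxy-2,4-dimethylpent-4-enal | C=C(C)C[C@](C)(O)C=O | intermediate
5 | (triphenylphosphoranylidene)ketene | O=C=C=P(c1ccccc1)(c1ccccc1)c1ccccc1 | starting material
6 | (S)-2,4-dimethyl-1-oxopent-4-en-2-yl 2-(triphenylphosphoranylidene)acetate | C=C(C)C[C@@](C)(C=O)OC(=O)C=P(c1ccccc1)(c1ccccc1)c1ccccc1 | intermediate
7 | (S)-5-methyl-5-(2-methylprop-2-en-1-yl)furan-2(5H)-one | C=C(C)C[C@]1(C)OC(=O)C=C1 | intermediate
8 | (5S)-5-(2-hydroperoxy-2-methoxypropyl)-5-methylfuran-2(5H)-one (both epimers at the ketal carbon) | COC(C)(OO)C[C@]1(C)OC(=O)C=C1 | intermediate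
9 | (1S,4S,6S)-4-methoxy-4,6-dimethyl-2,3,7-trioxabicyclo[4.3.0]nonan-8-one (major anomer, used with its C4 epimer) | CO[C@]1(C)C[C@]2(C)OC(=O)C[C@@H]2OO1 | intermediate
10 | prop-2-yn-1-ol | C#CCO | starting material
11 | dimethylaluminium (E)-3-(dimethylalumanyl)-2-methylprop-2-en-1-olate | C[Al](C)OC/C(C)=C/[Al](C)C | intermediate
12 | (E)-3-iodo-2-methylprop-2-en-1-ol | OC/C(C)=C/I | intermediate
13 | (E)-3-bromo-1-iodo-2-methylprop-1-ene | BrC/C(C)=C/I | intermediate
14 | (S)-4-benzyl-3-propanoyl-1,3-oxazolidin-2-one | CCC(=O)N1[C@@H](Cc2ccccc2)COC1=O | starting material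
15 | sodium (Z)-enolate of 14 | C/C=C(\[O-])N1[C@@H](Cc2ccccc2)COC1=O.[Na+] | intermediate
16 | (S)-4-benzyl-3-[(2R,4E)-5-iodo-2,4-dimethylpent-4-enoyl]-1,3-oxazolidin-2-one | I/C=C(\C)C[C@@H](C)C(=O)N1[C@@H](Cc2ccccc2)COC1=O | intermediate
17 | (2R,4E)-5-iodo-2,4-dimethylpent-4-en-1-ol | I/C=C(\C)C[C@@H](C)CO | intermediate
18 | (1E,4R)-1,5-diiodo-2,4-dimethylpent-1-ene | I/C=C(\C)C[C@@H](C)CI | intermediate
19 | bis[(2R,4E)-5-iodo-2,4-dimethylpent-4-en-1-yl]zinc | I/C=C(\C)C[C@@H](C)C[Zn]C[C@H](C)C/C(C)=C/I | intermediate
20 | (1S,6S)-4,6-dimethyl-8-oxo-2,3,7-trioxabicyclo[4.3.0]non-3-en-3-ium trifluoromethanesulfonate | CC1=[O+]O[C@H]2CC(=O)O[C@@]2(C)C1.[O-]S(=O)(=O)C(F)(F)F | intermediate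
21 | (1S,4R,6S)-4-[(2R,4E)-5-iodo-2,4-dimethylpent-4-en-1-yl]-4,6-dimethyl-2,3,7-trioxabicyclo[4.3.0]nonan-8-one | I/C=C(\C)C[C@@H](C)C[C@]1(C)C[C@]2(C)OC(=O)C[C@@H]2OO1 | intermediate
22 | but-2-yn-1-ylbenzene | CC#CCc1ccccc1 | starting material
23 | chlorobis(cyclopentadienyl)[(E)-4-phenylbut-2-en-2-yl]zirconium | C/C(=C\Cc1ccccc1)[Zr](Cl)(C1C=CC=C1)C1C=CC=C1 | intermediate
24 | chloro[(E)-4-phenylbut-2-en-2-yl]zinc | C/C(=C\Cc1ccccc1)[Zn]Cl | intermediate
25 | (1S,4R,6S)-4,6-dimethyl-4-[(2R,4E,6E)-2,4,6-trimethyl-8-phenylocta-4,6-dien-1-yl]-2,3,7-trioxabicyclo[4.3.0]nonan-8-one | CC(=C\Cc1ccccc1)/C=C(\C)C[C@@H](C)C[C@]1(C)C[C@]2(C)OC(=O)C[C@@H]2OO1 | target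

## Step count and least certain steps

Total: 11 steps. Longest linear sequence: 7 steps (steps 5, 6, 7, 8, 9, 10, 11, from 10); the core branch (steps 1 to 4) joins at step 10.

**Step 10 (key step, Proposed new method).** Three things may go wrong. The β-branched alkylzinc may transfer hydride to the cation (reduction at C6) instead of the alkyl group. The organozinc or the Lewis acid may break the O–O bond (Hock-type fragmentation of the cation, or ionisation of the ring C6–O1 bond). Facial selectivity may be lost if attack through a twist-boat on the open face competes with the axial path, which passes the axial C4 oxygen.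

The fallback uses known chemistry, sets out from 7 and 18, and returns at 21. Ozonolysis of 7 in CH2Cl2 with Me2S work-up should give the keto butenolide F1. Zinc insertion into the sp3 C–I bond of 18 (Zn dust, LiCl, THF) should give the alkylzinc iodide F2. MgCl2-promoted 1,2-addition of F2 to the ketone of F1, quenched cold to avoid oxa-Michael closure of the alkoxide, should give the tertiary alcohol F3 as both C6 epimers. Acid-catalysed perhydrolysis (50% H2O2, cat. H2SO4, Et2O, 0 °C; SN1 at the tertiary carbinol) should give the tertiary hydroperoxide F4. Et2NH in CF3CH2OH then closes the dioxane by oxa-Michael addition to give 21 together with its C6 epimer F5, to be separated by chromatography. This is the first-drawn route and gives up the control of C6.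

**Step 11.** Regiochemical leakage in the hydrozirconation is possible because CH3 and CH2Ph differ little in size, and it would give a branched diene isomer that is hard to remove at the end. The phosphine, zerovalent palladium or residual Zr–H may also reduce the O–O bond.

The fallback installs the diene before the peroxide is present; it sets out from 16, 22 and 9 and returns at 25. The same hydrozirconation, zinc transmetalation and palladium coupling applied to 16 should give the dienyl imide F6, which is purified from its regioisomer at this stage. LiBH4 then gives the dienol F7, and I2/PPh3/imidazole the dienyl iodide F8. Iodine–zinc exchange (Et2Zn, CuI) gives the bis(dienyl)zinc F9, and the alkylation of 9 under the conditions of step 10 gives 25 directly. The price is a diene that may compete as a π-nucleophile in that step.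

**Step 4.** The ozonide may fragment in the unwanted direction, which would leave the ketone without a hydroperoxy group. Ozone may attack the butenolide if overdosed, and the Michael closure may be incomplete or reversed by the amine.

The fallback sets out from 7 and returns at 8 and then 9; it makes no compound beyond F1 of the step 10 fallback. Ozonolysis with reductive work-up gives the keto butenolide F1, and acid-catalysed perhydrolysis in methanol (H2O2, MeOH, camphorsulfonic acid cat.) installs the OOH and OMe groups at C6 by nucleophilic addition instead of Criegee capture. Et2NH in CF3CH2OH then closes the ring as in step 4.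

**Step 3.** Addition of the hindered tertiary hydroxyl to the cumulene may be slow, and the α-hydroxy aldehyde may dimerise or condense at the temperature required.

The fallback sets out from 4 and returns at 7. Wittig methylenation (Ph3P=CH2, 2.2 equiv, THF) should give the vinyl carbinol F10, and acylation (acryloyl chloride, Et3N, DMAP) the acrylate F11. Ring-closing metathesis with the second-generation Grubbs catalyst (H2IMes)(PCy3)Cl2Ru=CHPh in CH2Cl2 at 40 °C should then close the five-membered butenolide in preference to the seven-membered ring through the 1,1-disubstituted alkene.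

## Further compounds

F1 | step 10 | (S)-5-methyl-5-(2-oxopropyl)furan-2(5H)-one | CC(=O)C[C@]1(C)OC(=O)C=C1
F2 | step 10 | iodo[(2R,4E)-5-iodo-2,4-dimethylpent-4-en-1-yl]zinc | I/C=C(\C)C[C@@H](C)C[Zn]I
F3 | step 10 | (5S)-5-[(4R,6E)-2-hydroxy-7-iodo-2,4,6-trimethylhept-6-en-1-yl]-5-methylfuran-2(5H)-one (both epimers at the carbinol carbon) | I/C=C(\C)C[C@@H](C)CC(C)(O)C[C@]1(C)OC(=O)C=C1
F4 | step 10 | (5S)-5-[(4R,6E)-2-hydroperoxy-7-iodo-2,4,6-trimethylhept-6-en-1-yl]-5-methylfuran-2(5H)-one (both epimers at the peroxide carbon) | I/C=C(\C)C[C@@H](C)CC(C)(OO)C[C@]1(C)OC(=O)C=C1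
F5 | step 10 | (1S,4S,6S)-4-[(2R,4E)-5-iodo-2,4-dimethylpent-4-en-1-yl]-4,6-dimethyl-2,3,7-trioxabicyclo[4.3.0]nonan-8-one | I/C=C(\C)C[C@@H](C)C[C@@]1(C)C[C@]2(C)OC(=O)C[C@@H]2OO1
F6 | step 11 | (S)-4-benzyl-3-[(2R,4E,6E)-2,4,6-trimethyl-8-phenylocta-4,6-dienoyl]-1,3-oxazolidin-2-one | CC(=C\Cc1ccccc1)/C=C(\C)C[C@@H](C)C(=O)N1[C@@H](Cc2ccccc2)COC1=O
F7 | step 11 | (2R,4E,6E)-2,4,6-trimethyl-8-phenylocta-4,6-dien-1-ol | CC(=C\Cc1ccccc1)/C=C(\C)C[C@@H](C)CO
F8 | step 11 | [(2E,4E,7R)-8-iodo-3,5,7-trimethylocta-2,4-dien-1-yl]benzene | CC(=C\Cc1ccccc1)/C=C(\C)C[C@@H](C)CI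
F9 | step 11 | bis[(2R,4E,6E)-2,4,6-trimethyl-8-phenylocta-4,6-dien-1-yl]zinc | CC(=C\Cc1ccccc1)/C=C(\C)C[C@@H](C)C[Zn]C[C@H](C)C/C(C)=C/C(C)=C/Cc1ccccc1
F0 | step 4 | none | none
F10 | step 3 | (S)-3,5-dimethylhexa-1,5-dien-3-ol | C=C(C)C[C@](C)(O)C=C
F11 | step 3 | (S)-3,5-dimethylhexa-1,5-dien-3-yl prop-2-enoate | C=C(C)C[C@@](C)(C=C)OC(=O)C=C
A1 | alternative 1 | (5S)-5-[(4R,6E,8E)-2-hydroperoxy-2,4,6,8-tetramethyl-10-phenyldeca-6,8-dien-1-yl]-5-methylfuran-2(5H)-one (both epimers at the peroxide carbon) | CC(=C\Cc1ccccc1)/C=C(\C)C[C@@H](C)CC(C)(OO)C[C@]1(C)OC(=O)C=C1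
A2 | alternative 2 | 2-[(2R,4E)-5-iodo-4-methylpent-4-en-2-yl]-3,5-dimethylcyclohepta-3,5-dien-1-one | O=C1CC=C(C)C=C(C)C1[C@H](C)C/C(C)=C/I
A3 | alternative 2 | 2-[(2R,4E)-5-iodo-4-methylpent-4-en-2-yl]-1,8-dimethyl-6,7-dioxabicyclo[3.2.2]non-8-en-3-one (bridgeheads configured as C6 and C3 of the target) | O=C1C[C@@H]2OO[C@@](C)(C=C2C)C1[C@H](C)C/C(C)=C/I
A4 | alternative 3 | methyl 2-[(2R,3S)-3-[(4R,6E)-2-hydroperoxy-7-iodo-2,4,6-trimethylhept-6-en-1-yl]-3-methyloxiran-2-yl]acetate (both epimers at the peroxide carbon) | COC(=O)C[C@H]1O[C@@]1(C)CC(C)(OO)C[C@H](C)C/C(C)=C/I
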